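**Strategy.** The route rests on forging the bond between the exocyclic oxymethylene carbon and the cyclopentane carbon flanked by the methyl-bearing carbon and the carbon carrying the 1,3-diol arm. A copper-catalysed 1,4-addition of a silylmethyl Grignard reagent (a masked hydroxymethyl group) to an enantiopure 4-substituted cyclopent-2-enone, followed in the same flask by methylation of the enolate, makes this bond and two adjacent stereocentres in one operation. On the all-trans five-membered ring (ring A) each new group enters anti to its neighbour, so the single bought stereocentre relays the others. The two identical acyl arms, made by a chirality-transferring Johnson–Claisen rearrangement, are attached by one double Mitsunobu esterification and unveiled last.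

Key step: step 6

Remark on the chemistry: ring A is the cyclopentane. Its carbons are called Ca (bears the CH2O group), Cb (bears the methyl group), Cc (bears the ring oxygen), Cd (CH2) and Ce (bears the 1,3-diol arm). "Up/down" refers to ring A drawn with the Ce substituent up. Both acyl groups of the target are the same (3S,4E)-4-formyl-3-(2-oxoethyl)hex-4-enoyl unit, so one acid (19) serves twice. Compounds 1, 2, 7 and 13 are assumed to be commercially available.

**Step 1**
Reactants: 1 (1S,4R)-cis-4-acetoxycyclopent-2-en-1-ol, 2 dimethyl malonate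
Product: 3 dimethyl 2-[(1R,4S)-4-hydroxycyclopent-2-en-1-yl]propanedioate (malonate cis to OH)
Conditions: NaH (1.3 equiv), 2 (1.5 equiv), THF, 0 °C; then 1, Pd(PPh3)4 (3 mol %), THF, 45 °C
Reagents that add atoms: none
Why: Tsuji–Trost allylic alkylation: zerovalent palladium ionises the acetate with inversion and the soft malonate attacks the allyl terminus remote from the hydroxyl with a second inversion, so the malonate replaces the acetate with net retention and the bought stereocentre becomes Ce.

**Step 2**
Reactants: 3 dimethyl 2-[(1R,4S)-4-hydroxycyclopent-2-en-1-yl]propanedioate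
Product: 4 2-[(1R,4S)-4-hydroxycyclopent-2-en-1-yl]propane-1,3-diol
Conditions: LiAlH4 (3 equiv), THF, 0 °C → rt; Fieser work-up
Reagents that add atoms: none
Why: Hydride reduction of both ester groups gives the 2-substituted propane-1,3-diol arm of the target; no stereocentre is touched.

**Step 3**
Reactants: 4 2-[(1R,4S)-4-hydroxycyclopent-2-en-1-yl]propane-1,3-diol
Product: 5 (1S,4R)-4-(2,2-dimethyl-1,3-dioxan-5-yl)cyclopent-2-en-1-ol
Conditions: 2,2-dimethoxypropane, PPTS (cat.), acetone, rt
Reagents that add atoms: 2,2-dimethoxypropane, COC(C)(C)OC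
Why: Acid-catalysed transketalisation gives the thermodynamically favoured six-membered acetonide of the 1,3-diol and leaves the secondary allylic alcohol free.

**Step 4**
Reactants: 5 (1S,4R)-4-(2,2-dimethyl-1,3-dioxan-5-yl)cyclopent-2-en-1-ol
Product: 6 (4R)-4-(2,2-dimethyl-1,3-dioxan-5-yl)cyclopent-2-en-1-one
Conditions: MnO2 (activated, excess), CH2Cl2, rt
Reagents that add atoms: none
Why: Neutral allylic oxidation with MnO2 gives the enone without base, so the γ-stereocentre (Ce) should not be deprotonated.

**Step 5**
Reactants: 7 (chloromethyl)dimethyl(propan-2-yloxy)silane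
Product: 8 {[dimethyl(propan-2-yloxy)silyl]methyl}magnesium chloride
Conditions: Mg turnings, BrCH2CH2Br (cat.), THF, 45 °C
Reagents that add atoms: magnesium, [Mg]
Why: Grignard formation from the α-silyl chloride gives Tamao's hydroxymethyl anion equivalent, whose C–Si bond is later oxidised to C–OH.

**Step 6**
Reactants: 6 (4R)-4-(2,2-dimethyl-1,3-dioxan-5-yl)cyclopent-2-en-1-one, 8 {[dimethyl(propan-2-yloxy)silyl]methyl}magnesium chloride
Product: 10 (2R,3S,4S)-4-(2,2-dimethyl-1,3-dioxan-5-yl)-3-{[dimethyl(propan-2-yloxy)silyl]methyl}-2-methylcyclopentan-1-one, via chloromagnesium enolate 9 (not isolated)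
Conditions: 8 (1.4 equiv), CuBr·SMe2 (10 mol %), THF, −78 °C; then HMPA, MeI (6 equiv), −78 → −10 °C
Reagents that add atoms: iodomethane, CI
Why: The Grignard reagent transmetalates to a silylmethylcopper species that adds 1,4 to the enone (π-complex, trivalent-copper β-adduct, reductive elimination), creating the bond between the silylmethyl carbon (the future CH2O carbon) and ring carbon Ca and leaving a regiodefined chloromagnesium enolate, which HMPA makes nucleophilic enough for C-methylation by MeI. The closest known reaction type is the copper-catalysed conjugate addition–enolate alkylation (three-component coupling) of 4-substituted cyclopent-2-enones, here run with a silylmethyl Grignard reagent as hydroxymethyl anion equivalent. No ring is closed. The configuration at Ca is controlled by the dioxanyl group on the neighbouring Ce, which shields one face of the flat enone so that the reagent enters anti to it; the configuration at Cb is controlled by the new silylmethyl group on Ca, anti to which MeI approaches the enolate, so the 2,3-trans-3,4-trans ketone should result. The step needs 1,4- over 1,2-selectivity (secured by copper), face selectivity (secured by the Ce substituent directly beside the reacting carbon) and mono-C-methylation at Cb without enolate equilibration (secured by low temperature, HMPA and an excess of the small, fast electrophile).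

**Step 7**
Reactants: 10 (2R,3S,4S)-4-(2,2-dimethyl-1,3-dioxan-5-yl)-3-{[dimethyl(propan-2-yloxy)silyl]methyl}-2-methylcyclopentan-1-one
Product: 12 (1S,2R,3S,4R)-4-(2,2-dimethyl-1,3-dioxan-5-yl)-3-(hydroxymethyl)-2-methylcyclopentan-1-ol, via lithium alkoxide 11 (not isolated)
Conditions: LiBH(s-Bu)3 (1.3 equiv), THF, −78 °C; then KF, KHCO3, 30 % H2O2, THF/MeOH, 0 → 40 °C
Reagents that add atoms: hydrogen peroxide, OO
Why: The bulky hydride should attack the ketone anti to the adjacent Cb methyl group (OH cis to methyl at Cc, as in reductions of 2,3-trans-disubstituted cyclopentanones), and the peroxide work-up doubles as the Tamao–Fleming oxidation that turns the C–Si bond into the primary alcohol.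

**Step 8**
Reactants: 13 (2S)-but-3-yn-2-ol
Product: 15 (2S,3E)-3-methylhepta-3,6-dien-2-ol, via alkenylalane 14 (not isolated)
Conditions: Me3Al (3 equiv), Cp2ZrCl2 (0.25 equiv), CH2Cl2, 0 °C → rt; then allyl bromide, Pd(PPh3)4 (5 mol %), THF, rt
Reagents that add atoms: trimethylaluminium, C[Al](C)C; allyl bromide, C=CCBr
Why: Zirconium-catalysed syn-carboalumination (Negishi) places methyl on the internal and aluminium on the terminal alkyne carbon, and palladium-catalysed cross-coupling of the alkenylalane with allyl bromide proceeds with retention to the (E)-1,4-diene; the carbinol stereocentre is untouched.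

**Step 9**
Reactants: 15 (2S,3E)-3-methylhepta-3,6-dien-2-ol
Product: 17 methyl (3S)-3-[(2E)-but-2-en-2-yl]hex-5-enoate, via ketene acetal 16 (not isolated)
Conditions: MeC(OMe)3 (6 equiv), EtCO2H (cat.), xylene, 135 °C, removal of MeOH
Reagents that add atoms: trimethyl orthoacetate, CC(OC)(OC)OC
Why: Johnson–Claisen rearrangement through a chair transition state with the carbinol methyl group equatorial transfers the (S)-carbinol chirality suprafacially to the new (S)-configured carbon that carries the CH2CO2Me group.

**Step 10**
Reactants: 17 methyl (3S)-3-[(2E)-but-2-en-2-yl]hex-5-enoate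
Product: 18 methyl (3S,4E)-4-formyl-3-(prop-2-en-1-yl)hex-4-enoate
Conditions: SeO2 (1.5 equiv), 1,4-dioxane, 85 °C
Reagents that add atoms: selenium dioxide, O=[Se]=O
Why: Riley allylic oxidation (ene reaction, then 2,3-sigmatropic shift) attacks the methyl group on the more substituted end of the trisubstituted alkene (CH3 before CH) and should give the (E)-enal, which is also the thermodynamically preferred geometry; the terminal alkene reacts far more slowly.

**Step 11**
Reactants: 18 methyl (3S,4E)-4-formyl-3-(prop-2-en-1-yl)hex-4-enoate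
Product: 19 (3S,4E)-4-formyl-3-(prop-2-en-1-yl)hex-4-enoic acid
Conditions: Me3SnOH (5 equiv), 1,2-dichloroethane, 70 °C; 1 M HCl work-up
Reagents that add atoms: trimethyltin hydroxide, C[Sn](C)(C)O
Why: Tin-hydroxide-mediated methyl ester hydrolysis is nearly neutral and should spare the base-sensitive enal that aqueous hydroxide could attack.

**Step 12**
Reactants: 12 (1S,2R,3S,4R)-4-(2,2-dimethyl-1,3-dioxan-5-yl)-3-(hydroxymethyl)-2-methylcyclopentan-1-ol, 19 (3S,4E)-4-formyl-3-(prop-2-en-1-yl)hex-4-enoic acid (2.6 equiv)
Product: 20 bis-ester acetonide (ring A all-trans: Ce dioxanyl up, Ca CH2O-acyl down, Cb methyl up, Cc O-acyl down; both acyl groups = (3S,4E)-4-formyl-3-(prop-2-en-1-yl)hex-4-enoyl)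
Conditions: PPh3 (3.2 equiv), DIAD (3.2 equiv), toluene, 0 °C → rt
Reagents that add atoms: none
Why: Double Mitsunobu esterification: the primary alcohol is acylated without stereochemical consequence, while the activated ring carbinol at Cc is displaced by the carboxylate in an SN2 step with inversion, which places the acyloxy group trans to the Cb methyl group as the target requires.

**Step 13**
Reactants: 20 bis-ester acetonide
Product: 21 bis-ester diol (as 20, with the free 2-substituted propane-1,3-diol on Ce)
Conditions: AcOH/THF/H2O (3:1:1), 35 °C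
Reagents that add atoms: none
Why: Mild acid hydrolysis cleaves the 1,3-dioxane ketal, while esters, enals and terminal alkenes are inert to dilute acetic acid.

**Step 14**
Reactants: 21 bis-ester diol
Product: 23 target compound CNP0313563.1, via bis-ozonide 22 (not isolated)
Conditions: O3, CH2Cl2, −78 °C, Sudan Red 7B as end-point indicator; then PPh3 (2.5 equiv), −78 °C → rt
Reagents that add atoms: ozone, [O-][O+]=O
Why: Chemoselective ozonolysis: the electron-rich monosubstituted alkenes undergo 1,3-dipolar cycloaddition with electrophilic ozone much faster than the formyl-conjugated trisubstituted alkenes, and PPh3 reduces the ozonides to the two CH2CHO groups under neutral conditions that leave the free 1,3-diol untouched.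

**Compound list**

1 | (1S,4R)-cis-4-acetoxycyclopent-2-en-1-ol | O[C@H]1C[C@@H](OC(C)=O)C=C1 | starting material
2 | dimethyl malonate | COC(=O)CC(=O)OC | starting material
3 | dimethyl 2-[(1R,4S)-4-hydroxycyclopent-2-en-1-yl]propanedioate | O[C@H]1C[C@@H](C(C(=O)OC)C(=O)OC)C=C1 | intermediate
4 | 2-[(1R,4S)-4-hydroxycyclopent-2-en-1-yl]propane-1,3-diol | O[C@H]1C[C@@H](C(CO)CO)C=C1 | intermediate
5 | (1S,4R)-4-(2,2-dimethyl-1,3-dioxan-5-yl)cyclopent-2-en-1-ol | O[C@H]1C[C@@H](C2COC(C)(C)OC2)C=C1 | intermediate
6 | (4R)-4-(2,2-dimethyl-1,3-dioxan-5-yl)cyclopent-2-en-1-one | O=C1C[C@@H](C2COC(C)(C)OC2)C=C1 | intermediate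
7 | (chloromethyl)dimethyl(propan-2-yloxy)silane | CC(C)O[Si](C)(C)CCl | starting material
8 | {[dimethyl(propan-2-yloxy)silyl]methyl}magnesium chloride | CC(C)O[Si](C)(C)C[Mg]Cl | intermediate
9 | chloromagnesium (3S,4S)-4-(2,2-dimethyl-1,3-dioxan-5-yl)-3-{[dimethyl(propan-2-yloxy)silyl]methyl}cyclopent-1-en-1-olate | CC(C)O[Si](C)(C)C[C@@H]1C=C(O[Mg]Cl)C[C@H]1C2COC(C)(C)OC2 | intermediate
10 | (2R,3S,4S)-4-(2,2-dimethyl-1,3-dioxan-5-yl)-3-{[dimethyl(propan-2-yloxy)silyl]methyl}-2-methylcyclopentan-1-one | CC(C)O[Si](C)(C)C[C@@H]1[C@@H](C)C(=O)C[C@H]1C2COC(C)(C)OC2 | intermediate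
11 | lithium (1S,2R,3S,4S)-4-(2,2-dimethyl-1,3-dioxan-5-yl)-3-{[dimethyl(propan-2-yloxy)silyl]methyl}-2-methylcyclopentan-1-olate | CC(C)O[Si](C)(C)C[C@@H]1[C@@H](C)[C@@H](O[Li])C[C@H]1C2COC(C)(C)OC2 | intermediate
12 | (1S,2R,3S,4R)-4-(2,2-dimethyl-1,3-dioxan-5-yl)-3-(hydroxymethyl)-2-methylcyclopentan-1-ol | OC[C@@H]1[C@@H](C)[C@@H](O)C[C@H]1C2COC(C)(C)OC2 | intermediate
13 | (2S)-but-3-yn-2-ol | C[C@H](O)C#C | starting material
14 | dimethylaluminium alkoxide of (2S,3E)-4-(dimethylalumanyl)-3-methylbut-3-en-2-ol | C[C@H](O[Al](C)C)/C(C)=C/[Al](C)C | intermediate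
15 | (2S,3E)-3-methylhepta-3,6-dien-2-ol | C[C@H](O)/C(C)=C/CC=C | intermediate
16 | (2S,3E)-2-[(1-methoxyethenyl)oxy]-3-methylhepta-3,6-diene (mixed ketene acetal) | C[C@H](OC(=C)OC)/C(C)=C/CC=C | intermediate
17 | methyl (3S)-3-[(2E)-but-2-en-2-yl]hex-5-enoate | C/C=C(C)/[C@@H](CC=C)CC(=O)OC | intermediate
18 | methyl (3S,4E)-4-formyl-3-(prop-2-en-1-yl)hex-4-enoate | C/C=C(/C=O)[C@@H](CC=C)CC(=O)OC | intermediate
19 | (3S,4E)-4-formyl-3-(prop-2-en-1-yl)hex-4-enoic acid | C/C=C(/C=O)[C@@H](CC=C)CC(=O)O | intermediate
20 | bis-ester acetonide (all-trans ring A; both acyl groups (3S,4E)-4-formyl-3-(prop-2-en-1-yl)hex-4-enoyl) | C/C=C(/C=O)[C@@H](CC=C)CC(=O)OC[C@@H]1[C@@H](C)[C@H](OC(=O)C[C@H](CC=C)/C(C=O)=C\C)C[C@H]1C2COC(C)(C)OC2 | intermediate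
21 | bis-ester diol (as 20 with free propane-1,3-diol arm) | C/C=C(/C=O)[C@@H](CC=C)CC(=O)OC[C@@H]1[C@@H](C)[C@H](OC(=O)C[C@H](CC=C)/C(C=O)=C\C)C[C@H]1C(CO)CO | intermediate
22 | bis(1,2,4-trioxolane) of 21 (both terminal alkenes as secondary ozonides, trioxolane carbons as epimer mixture) | C/C=C(/C=O)[C@@H](CC3OCOO3)CC(=O)OC[C@@H]1[C@@H](C)[C@H](OC(=O)C[C@H](CC4OCOO4)/C(C=O)=C\C)C[C@H]1C(CO)CO | intermediate
23 | CNP0313563.1 | C/C=C(/C=O)[C@@H](CC=O)CC(=O)OC[C@@H]1[C@@H](C)[C@H](OC(=O)C[C@H](CC=O)/C(C=O)=C\C)C[C@H]1C(CO)CO | target

**Total step count:** 14 steps.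
**Longest linear sequence:** 9 steps (steps 1, 2, 3, 4, 6, 7, 12, 13, 14). Steps 5 and 8–11 are side branches.

**Three steps most likely to fail**

1. Step 12 (double Mitsunobu). The invertive displacement at the hindered ring carbinol Cc, which sits next to the cis methyl group, may stall with a weakly acidic aliphatic carboxylic acid. Elimination to a cyclopentene or alkylation of the reduced azodicarboxylate could then take over, and the phosphine may add reversibly to the enal of the acid. The fallback separates inversion from attachment of the valuable acid. It sets out from diol 12: Mitsunobu reaction with the more acidic 4-nitrobenzoic acid (PPh3, DIAD, toluene) should give the inverted bis(4-nitrobenzoate) F1. Methanolysis (K2CO3, MeOH) gives the all-trans diol F2. A non-invertive carbodiimide esterification of both hydroxyl groups with acid 19 (EDC·HCl, DMAP, CH2Cl2) returns to the route at compound 20.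

2. Step 6 (key step). The chloromagnesium enolate may be methylated too slowly. Proton transfer between enolate and product would then give regioisomeric or double methylation, and the silylmethyl group may transfer sluggishly from copper. The fallback sets out from enone 6: the same copper-catalysed addition of 8 is run with Me3SiCl as activator and trap, and the regiodefined trimethylsilyl enol ether F3 is isolated. Fluoride-induced alkylation (anhydrous benzyltrimethylammonium fluoride, MeI, THF, −78 °C → rt) then generates a naked enolate only in the presence of the electrophile and returns to the route at compound 10.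

3. Step 14 (selective ozonolysis). Over-oxidation may set in, that is, ozone may begin to cleave the ethylidene double bonds of the two enals before both terminal alkenes are consumed. The fallback sets out from diol 21: osmium-catalysed dihydroxylation (OsO4 cat., N-methylmorpholine N-oxide, acetone/H2O), which discriminates more strongly against electron-poor alkenes, should give the bis(1,2-diol) F4 as a mixture of epimers at the new carbinol carbons. Glycol cleavage with NaIO4 (THF/pH 7 buffer, 0 °C) does not touch the 1,3-diol and returns to the route at compound 23.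

**Further compounds**

F1 | step 12 | bis(4-nitrobenzoate) of the Cc-inverted diol (acetonide retained) | [O-][N+](=O)c1ccc(cc1)C(=O)OC[C@@H]1[C@@H](C)[C@H](OC(=O)c3ccc(cc3)[N+](=O)[O-])C[C@H]1C2COC(C)(C)OC2
F2 | step 12 | (1R,2R,3S,4R)-4-(2,2-dimethyl-1,3-dioxan-5-yl)-3-(hydroxymethyl)-2-methylcyclopentan-1-ol (all-trans diol) | OC[C@@H]1[C@@H](C)[C@H](O)C[C@H]1C2COC(C)(C)OC2
F3 | step 6 | trimethylsilyl enol ether of the 1,4-adduct | CC(C)O[Si](C)(C)C[C@@H]1C=C(O[Si](C)(C)C)C[C@H]1C2COC(C)(C)OC2
F4 | step 14 | bis(1,2-diol) of 21 (new carbinol carbons as epimer mixture) | C/C=C(/C=O)[C@@H](CC(O)CO)CC(=O)OC[C@@H]1[C@@H](C)[C@H](OC(=O)C[C@H](CC(O)CO)/C(C=O)=C\C)C[C@H]1C(CO)CO
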